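**Plan**

- Retrosynthetic cuts: first the helper methoxy group on C2, then the C2–C3 bond of the dihydropyran ring together with the C4–H bond (one redox-neutral event), then the quinone oxygen para to the ring B phenol, then C3=C4 (Wittig).
- Enabling feature: C2 is an O1-bound CH2 lying 1,5 to C4, and C3 is bonded to quinone C5, so it is the γ-carbon of the C6=C5/C1=O enone. The target is therefore a redox isomer of an (E)-styrylquinone whose ring A carries an ortho O–CH2–X ether.
- Key event: with X = OMe (a MOM acetal as hydride donor), a [1,5]-hydride shift from O–CH2–O to C4 gives a dioxocarbenium/quinone-dienolate zwitterion that closes C3 onto C2. This forms the dihydropyran ring (the only ring made in the route) and returns the quinone.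
- Forward order: ring A aldehyde 4 and ring B phosphonium salt 7 give E stilbene 10; Teuber oxidation builds the quinone ring (11); hydride shift/ring closure gives 13; ionic removal of the C2 methoxy helper gives 14.
- Stereochemistry: the single stereocenter C3 is created in the ring closure under control of a chiral Sc(OTf)3–pybox complex chelated to the quinone. The C2 acetal center is transient and is erased in step 8.

Key step: step 7

Remark: the (3S) descriptor is read from the target SMILES; the sense of induction of the scandium–pybox complex in step 7 cannot be predicted with confidence, so Ph-pybox stands for whichever ligand antipode delivers (3S).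

**Route**

Step 1
Reactants: 1 2,3,4-trimethoxyphenol
Product: 3 2-hydroxy-3,4,5-trimethoxybenzaldehyde, via hydroxymethyl phenol 2 (not isolated)
Conditions: MgCl2, Et3N, (CH2O)n, MeCN, reflux; aqueous HCl work-up
Reagents that add atoms: paraformaldehyde (reacts as formaldehyde), C=O
Why: Magnesium-phenoxide-mediated ortho-formylation (Casnati–Skattebøl reaction) delivers formaldehyde to the only free position ortho to the hydroxyl group, and the hydroxymethyl intermediate 2 is oxidised in the flask by a second formaldehyde through an Oppenauer-type hydride transfer.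

Step 2
Reactants: 3 2-hydroxy-3,4,5-trimethoxybenzaldehyde
Product: 4 3,4,5-trimethoxy-2-(methoxymethoxy)benzaldehyde
Conditions: NaH, DMF, 0 °C; MOMCl, 0 °C → rt
Reagents that add atoms: chloromethyl methyl ether (MOMCl), COCCl
Why: Williamson etherification of the sodium phenoxide protects the phenol and at the same time installs the O–CH2–OMe acetal whose carbon becomes C2 and whose C–H bond is the hydride donor of step 7.

Step 3
Reactants: 5 2-hydroxy-3,4-dimethoxybenzaldehyde
Product: 6 6-(hydroxymethyl)-2,3-dimethoxyphenol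
Conditions: NaBH4, MeOH, 0 °C
Reagents that add atoms: none
Why: Chemoselective borohydride reduction of the aryl aldehyde to the benzylic alcohol should proceed cleanly in the presence of the free phenol.

Step 4
Reactants: 6 6-(hydroxymethyl)-2,3-dimethoxyphenol
Product: 7 (2-hydroxy-3,4-dimethoxybenzyl)triphenylphosphonium bromide
Conditions: PPh3·HBr, MeCN, reflux
Reagents that add atoms: triphenylphosphine hydrobromide, Br.c1ccc(cc1)P(c1ccccc1)c1ccccc1
Why: Ortho-hydroxybenzylic alcohols are converted by PPh3·HBr directly into (2-hydroxybenzyl)phosphonium salts through acid-promoted loss of water and capture of the benzylic cation (ortho-quinone methide) by the phosphine, so the phenol needs no protection.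

Step 5
Reactants: 7 (2-hydroxy-3,4-dimethoxybenzyl)triphenylphosphonium bromide; 4 3,4,5-trimethoxy-2-(methoxymethoxy)benzaldehyde
Product: 10 2,3-dimethoxy-6-[(E)-2-[3,4,5-trimethoxy-2-(methoxymethoxy)phenyl]ethenyl]phenol, via phosphonium ylide 8 (not isolated), via Z stilbene 9 (not isolated)
Conditions: LiN(SiMe3)2 (2.2 equiv), THF, −78 → 0 °C; 4, 0 °C → rt; then PhSSPh (10 mol %), THF, reflux
Reagents that add atoms: none
Why: Wittig olefination of aldehyde 4 by the semi-stabilised phenoxide ylide 8 forms the C3=C4 bond, and thiyl-radical addition–elimination (catalytic PhSSPh) should equilibrate the Z isomer 9 to the thermodynamically favoured E stilbene 10, the MOM acetal being stable to base.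

Step 6
Reactants: 10 2,3-dimethoxy-6-[(E)-2-[3,4,5-trimethoxy-2-(methoxymethoxy)phenyl]ethenyl]phenol
Product: 11 2,3-dimethoxy-5-[(E)-2-[3,4,5-trimethoxy-2-(methoxymethoxy)phenyl]ethenyl]cyclohexa-2,5-diene-1,4-dione
Conditions: (KSO3)2NO (2.5 equiv), KH2PO4, acetone–H2O, rt
Reagents that add atoms: potassium nitrosodisulfonate (Fremy's salt), [K+].[K+].[O]N(S(=O)(=O)[O-])S(=O)(=O)[O-]
Why: In the Teuber oxidation the phenoxyl radical is trapped by a second equivalent of the nitroxide at the free position para to the hydroxyl group and loss of HN(SO3K)2 gives the para-quinone, while the fully etherified ring A cannot form a phenoxyl radical and should be left untouched.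

Step 7
Reactants: 11 2,3-dimethoxy-5-[(E)-2-[3,4,5-trimethoxy-2-(methoxymethoxy)phenyl]ethenyl]cyclohexa-2,5-diene-1,4-dione
Product: 13 5-[(2RS,3S)-2,6,7,8-tetramethoxy-3,4-dihydro-2H-chromen-3-yl]-2,3-dimethoxycyclohexa-2,5-diene-1,4-dione, via zwitterion 12 (not isolated)
Conditions: Sc(OTf)3 (10 mol %), Ph-pybox (12 mol %, antipode delivering 3S), 4 Å MS, ClCH2CH2Cl, 40 °C, dark
Reagents that add atoms: none
Why: Proposed new method: the scandium center chelates the quinone C1=O and the neighbouring 2-OMe group and so activates the vinylogous acceptor C4=C3–C5=C6–C1=O, the acetal C–H of the O–CH2–OMe group shifts as hydride to C4 through a six-membered transition state ([1,5]-hydride shift), and the resulting zwitterion 12, a dioxocarbenium ion paired with a scandium dienolate, collapses by attack of its γ-carbon C3 on the carbenium carbon C2, which forms the C2–C3 bond and restores the quinone. The closest known reaction type is the Lewis-acid-catalysed 1,5-hydride shift/ring closure (internal redox, tert-amino-effect type) of ortho-alkoxyaryl alkylidene malonates to chromans; new here are the quinone as vinylogous acceptor, the formaldehyde acetal as donor and a tertiary stereocenter on the acceptor carbon. The dihydropyran ring closes in a 6-endo-trig mode at the O1=C2 carbenium bond (6-enolexo with respect to the exocyclic C3=C5 dienolate bond). C3 is set in this C–C bond formation by the chiral Sc(OTf)3–pybox complex, which stays bound to the dienolate oxygen and the adjacent methoxy group and should shield one face of the C3=C5 bond, while the C2 center forms without control and is removed in step 8. The step needs hydride donation from the acetal CH2 only, delivery to C4 only and C-alkylation at C3, and the substrate secures this because only that C–H bond is flanked by two oxygens and lies 1,5 to C4 (the flanking ring A methoxy group pushes the acetal toward the alkene) and only C3 can reach C2 through a six-membered ring.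

Step 8
Reactants: 13 5-[(2RS,3S)-2,6,7,8-tetramethoxy-3,4-dihydro-2H-chromen-3-yl]-2,3-dimethoxycyclohexa-2,5-diene-1,4-dione
Product: 14 abruquinone B, 2,3-dimethoxy-5-[(3S)-6,7,8-trimethoxy-3,4-dihydro-2H-chromen-3-yl]cyclohexa-2,5-diene-1,4-dione
Conditions: Et3SiH, BF3·OEt2, CH2Cl2, −78 → −30 °C
Reagents that add atoms: none
Why: Ionic hydrogenation of a cyclic O,O-acetal, well precedented for 2-alkoxychromans and chroman-2-ols, should remove the exocyclic methoxide from either C2 epimer to give one aryl-oxocarbenium ion that Et3SiH reduces to the C2 methylene without involving the C3 center.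

**Compound list**

1 | 2,3,4-trimethoxyphenol | COc1ccc(O)c(OC)c1OC | starting material
2 | 6-(hydroxymethyl)-2,3,4-trimethoxyphenol (formed as its magnesium phenoxide) | OCc1cc(OC)c(OC)c(OC)c1O | intermediate (not isolated)
3 | 2-hydroxy-3,4,5-trimethoxybenzaldehyde | O=Cc1cc(OC)c(OC)c(OC)c1O | intermediate
4 | 3,4,5-trimethoxy-2-(methoxymethoxy)benzaldehyde | O=Cc1cc(OC)c(OC)c(OC)c1OCOC | intermediate
5 | 2-hydroxy-3,4-dimethoxybenzaldehyde | O=Cc1ccc(OC)c(OC)c1O | starting material
6 | 6-(hydroxymethyl)-2,3-dimethoxyphenol | OCc1ccc(OC)c(OC)c1O | intermediate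
7 | (2-hydroxy-3,4-dimethoxybenzyl)triphenylphosphonium bromide | [Br-].Oc1c(OC)c(OC)ccc1C[P+](c1ccccc1)(c1ccccc1)c1ccccc1 | intermediate
8 | lithium 2,3-dimethoxy-6-[(triphenylphosphoranylidene)methyl]phenolate (phenoxide ylide) | [Li+].[O-]c1c(OC)c(OC)ccc1C=P(c1ccccc1)(c1ccccc1)c1ccccc1 | intermediate (not isolated)
9 | 2,3-dimethoxy-6-[(Z)-2-[3,4,5-trimethoxy-2-(methoxymethoxy)phenyl]ethenyl]phenol | COCOc1c(/C=C\c2ccc(OC)c(OC)c2O)cc(OC)c(OC)c1OC | intermediate (not isolated)
10 | 2,3-dimethoxy-6-[(E)-2-[3,4,5-trimethoxy-2-(methoxymethoxy)phenyl]ethenyl]phenol | COCOc1c(/C=C/c2ccc(OC)c(OC)c2O)cc(OC)c(OC)c1OC | intermediate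
11 | 2,3-dimethoxy-5-[(E)-2-[3,4,5-trimethoxy-2-(methoxymethoxy)phenyl]ethenyl]cyclohexa-2,5-diene-1,4-dione | COC1=C(OC)C(=O)C(/C=C/c2cc(OC)c(OC)c(OC)c2OCOC)=CC1=O | intermediate
12 | zwitterion after the hydride shift: aryl dioxocarbenium ion (ArO+=CH–OMe) on ring A, C4H2, exocyclic C3=C5 dienolate of the quinone (drawn without the scandium center) | COC1=C(OC)C(=O)C(=CCc2cc(OC)c(OC)c(OC)c2[O+]=COC)C=C1[O-] | intermediate (not isolated)
13 | 5-[(2RS,3S)-2,6,7,8-tetramethoxy-3,4-dihydro-2H-chromen-3-yl]-2,3-dimethoxycyclohexa-2,5-diene-1,4-dione (both C2 epimers) | COC1=C(OC)C(=O)C([C@H]2C(OC)Oc3c(cc(OC)c(OC)c3OC)C2)=CC1=O | intermediate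
14 | abruquinone B, 2,3-dimethoxy-5-[(3S)-6,7,8-trimethoxy-3,4-dihydro-2H-chromen-3-yl]cyclohexa-2,5-diene-1,4-dione | COC1=C(OC)C(=O)C([C@H]2COc3c(cc(OC)c(OC)c3OC)C2)=CC1=O | target

**Step count and risks**

Total steps: 8. Longest linear sequence: 6 steps (steps 1, 2, 5, 6, 7, 8 from 1; equally steps 3, 4, 5, 6, 7, 8 from 5).

Steps most likely to fail:

1. Step 7 (proposed new method). The hydride shift may not start because C4 is the donor-substituted end of a push–pull alkene. The Lewis acid may instead ionise the MOM acetal. The ring closure may also proceed with poor facial selectivity at C3, because the chiral ligand sits several atoms away from the bond being formed, and the product may lose configuration through Lewis-acid-promoted tautomerisation to the quinone methide. Fallback by known chemistry, setting out from 1 and 5 and coming back to the route at 14: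
   - Ortho-acetylation of 1 (AcOH, BF3·OEt2, 90 °C) should give 1-(2-hydroxy-3,4,5-trimethoxyphenyl)ethanone F1.
   - Benzylation of 5 (BnBr, K2CO3, DMF) should give 2-(benzyloxy)-3,4-dimethoxybenzaldehyde F2.
   - Claisen–Schmidt condensation of F1 and F2 (KOH, EtOH) should give the chalcone (E)-3-[2-(benzyloxy)-3,4-dimethoxyphenyl]-1-(2-hydroxy-3,4,5-trimethoxyphenyl)prop-2-en-1-one F3.
   - Oxidative 1,2-aryl shift with Tl(NO3)3·3H2O (trivalent thallium) in MeOH/HC(OMe)3 should give the acetal 2-[2-(benzyloxy)-3,4-dimethoxyphenyl]-1-(2-hydroxy-3,4,5-trimethoxyphenyl)-3,3-dimethoxypropan-1-one F4.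
   - Ring closure in HCl/MeOH should give the isoflavone 3-[2-(benzyloxy)-3,4-dimethoxyphenyl]-6,7,8-trimethoxy-4H-chromen-4-one F5.
   - Noyori–Ikariya transfer hydrogenation with RuCl(p-cymene)[(S,S)-TsDPEN] or its mirror image (HCO2H/Et3N, EtOAc, 40 °C) reduces the C2=C3 bond and then, with dynamic kinetic resolution of the isoflavanone, the ketone. It should give the cis alcohol (3S,4S)-3-[2-(benzyloxy)-3,4-dimethoxyphenyl]-6,7,8-trimethoxychroman-4-ol F6.
   - Hydrogenolysis (H2, Pd/C, AcOH/EtOAc) of the benzylic C4–OH and of the benzyl ether should give 2,3-dimethoxy-6-[(3S)-6,7,8-trimethoxychroman-3-yl]phenol F7.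
   - Teuber oxidation of F7 with (KSO3)2NO, KH2PO4 in acetone–H2O should give 14.

2. Step 8. Three processes threaten it: ionisation of the endocyclic C2–O1 bond, which after reduction leaves a ring-opened methyl ether; elimination of the oxocarbenium ion to the enol ether with loss of configuration at C3, whose C–H bond is acidified by the quinone; and hydride transfer from the silane to the Lewis-acid-activated quinone. The fallback masks the quinone before the deoxygenation, setting out from 13 and coming back at 14:
   - Reductive acetylation (Zn, Ac2O, NaOAc, rt) should give 2,3-dimethoxy-5-[(2RS,3S)-2,6,7,8-tetramethoxychroman-3-yl]-1,4-phenylene diacetate F8, in which C3 carries an ordinary electron-rich aryl group.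
   - Ionic hydrogenation (Et3SiH, TMSOTf, CH2Cl2, −78 °C) should give 2,3-dimethoxy-5-[(3S)-6,7,8-trimethoxychroman-3-yl]-1,4-phenylene diacetate F9.
   - Acidic methanolysis (HCl, degassed MeOH) followed by oxidation of the hydroquinone with FeCl3·6H2O in aqueous MeOH at 0 °C should give 14 without exposing the quinone to base.

3. Step 6. The phenoxyl radical is delocalised through the ortho vinyl group onto the stilbene carbon, so radical coupling there (benzofuran-type oxidative cyclisation, oligomerisation) may compete with para-oxygenation. The fallback replaces the radical oxidation by ionic para-amination, setting out from 10 and coming back at 11: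
   - Azo coupling of the phenoxide of 10 with 4-sulfobenzenediazonium chloride (from sulfanilic acid, NaNO2, HCl; aqueous NaOH, 0 °C) should give 4-[(E)-{4-hydroxy-2,3-dimethoxy-5-[(E)-2-[3,4,5-trimethoxy-2-(methoxymethoxy)phenyl]ethenyl]phenyl}diazenyl]benzenesulfonic acid F10.
   - Reduction with Na2S2O4 in aqueous EtOH should cleave the azo group to 4-amino-2,3-dimethoxy-6-[(E)-2-[3,4,5-trimethoxy-2-(methoxymethoxy)phenyl]ethenyl]phenol F11.
   - Oxidation of the para-aminophenol with FeCl3·6H2O in aqueous acetone at 0 °C and hydrolysis of the quinone imine should give 11.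

Further compounds

F1 | step 7 | 1-(2-hydroxy-3,4,5-trimethoxyphenyl)ethanone | CC(=O)c1cc(OC)c(OC)c(OC)c1O
F2 | step 7 | 2-(benzyloxy)-3,4-dimethoxybenzaldehyde | O=Cc1ccc(OC)c(OC)c1OCc1ccccc1
F3 | step 7 | (E)-3-[2-(benzyloxy)-3,4-dimethoxyphenyl]-1-(2-hydroxy-3,4,5-trimethoxyphenyl)prop-2-en-1-one | O=C(/C=C/c1ccc(OC)c(OC)c1OCc1ccccc1)c1cc(OC)c(OC)c(OC)c1O
F4 | step 7 | 2-[2-(benzyloxy)-3,4-dimethoxyphenyl]-1-(2-hydroxy-3,4,5-trimethoxyphenyl)-3,3-dimethoxypropan-1-one (racemic) | COC(OC)C(C(=O)c1cc(OC)c(OC)c(OC)c1O)c1ccc(OC)c(OC)c1OCc1ccccc1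
F5 | step 7 | 3-[2-(benzyloxy)-3,4-dimethoxyphenyl]-6,7,8-trimethoxy-4H-chromen-4-one | O=c1c(-c2ccc(OC)c(OC)c2OCc2ccccc2)coc2c(OC)c(OC)c(OC)cc12
F6 | step 7 | (3S,4S)-3-[2-(benzyloxy)-3,4-dimethoxyphenyl]-6,7,8-trimethoxychroman-4-ol (cis) | COc1ccc([C@H]2COc3c(OC)c(OC)c(OC)cc3[C@H]2O)c(OCc2ccccc2)c1OC
F7 | step 7 | 2,3-dimethoxy-6-[(3S)-6,7,8-trimethoxychroman-3-yl]phenol | COc1ccc([C@H]2COc3c(cc(OC)c(OC)c3OC)C2)c(O)c1OC
F8 | step 8 | 2,3-dimethoxy-5-[(2RS,3S)-2,6,7,8-tetramethoxychroman-3-yl]-1,4-phenylene diacetate | CC(=O)Oc1cc([C@H]2C(OC)Oc3c(cc(OC)c(OC)c3OC)C2)c(OC(C)=O)c(OC)c1OC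
F9 | step 8 | 2,3-dimethoxy-5-[(3S)-6,7,8-trimethoxychroman-3-yl]-1,4-phenylene diacetate | CC(=O)Oc1cc([C@H]2COc3c(cc(OC)c(OC)c3OC)C2)c(OC(C)=O)c(OC)c1OC
F10 | step 6 | 4-[(E)-{4-hydroxy-2,3-dimethoxy-5-[(E)-2-[3,4,5-trimethoxy-2-(methoxymethoxy)phenyl]ethenyl]phenyl}diazenyl]benzenesulfonic acid | COCOc1c(/C=C/c2cc(/N=N/c3ccc(cc3)S(=O)(=O)O)c(OC)c(OC)c2O)cc(OC)c(OC)c1OC
F11 | step 6 | 4-amino-2,3-dimethoxy-6-[(E)-2-[3,4,5-trimethoxy-2-(methoxymethoxy)phenyl]ethenyl]phenol | COCOc1c(/C=C/c2cc(N)c(OC)c(OC)c2O)cc(OC)c(OC)c1OC
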